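**Retrosynthetic overview**
1. Target ⇒ the 3‑OH / 9‑OTBS germacranolide. The last two operations are O3 acylation with (R)‑2‑methylbutanoic acid and O9 desilylation.
2. Both rings ⇒ one acyclic, fully oxygenated (2E,6Z,10E)‑farnesane chain (C6 enal, C12 methyl ester). A single SmI2 cascade closes C6–C7 (farnesyl C1–C10) to give the ten‑membered carbocycle first. O6→C12 then closes the γ‑lactone. The cascade sets C6, C7 and C11.
3. Chain ⇒ three C5 units joined head to tail by two catalytic asymmetric vinylogous aldol reactions (C2–C3 sets 3S, C8–C9 sets 9S).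
4. The 1(10)‑Z alkene is fixed by letting the first aldol adduct close to a δ‑lactone, which is reopened as a Weinreb amide.

**Assumptions**
- Germacrane numbering is used for positions. C3 is the acyloxy carbon, C4(C15)=C5 the E‑alkene, C6 the lactone carbinol carbon and C7 the ring‑fusion CH. C9 is the free carbinol and C1=C10(C14) the Z‑alkene. C11(C13) is the CH–CH3 of the lactone and C12 the lactone C=O.
- (R)‑2‑Methylbutanoic acid, (E)‑4,4‑dimethoxy‑2‑methylbut‑2‑enal (an industrial C5 carotenoid building block), 2‑methylbut‑3‑enoic acid, phenol and methyl tiglate are bought.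
- Catalyst antipodes are quoted for the facial sense needed (Si‑face attack on both enals). If the established sense of a ligand is the reverse, its mirror image is meant.

**Route**

Step 1
Reactants: 1 2‑methylbut‑3‑enoic acid (racemic); 2 phenol
Product: 3 phenyl 2‑methylbut‑3‑enoate (racemic)
Conditions: DCC, DMAP (5 mol %), CH2Cl2, 0 °C
Reagents that add atoms: none
Why: Steglich esterification at 0 °C keeps the alkene out of conjugation; the aryl ester allows soft enolisation and serves as the leaving group in step 2, and its stereocentre is lost on enolisation.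

Step 2
Reactants: 4 (2E)‑4,4‑dimethoxy‑2‑methylbut‑2‑enal; 3 phenyl 2‑methylbut‑3‑enoate
Product: 6 (6S)‑6‑[(2E)‑4,4‑dimethoxybut‑2‑en‑2‑yl]‑3‑methyl‑5,6‑dihydro‑2H‑pyran‑2‑one, via open-chain hydroxy phenyl ester 5 (not isolated)
Conditions: Cu(CH3CN)4PF6 (5 mol %), (S)‑DTBM‑SEGPHOS (6 mol %), Barton's base (10 mol %), THF, −20 °C → rt
Reagents that add atoms: none
Why: Direct catalytic asymmetric vinylogous aldol–lactonisation, in which the chiral monovalent‑copper dienolate attacks the Si face of the non‑enolisable enal through its γ‑carbon (sets 3S), and the Z‑enoate alkoxide expels phenoxide so that the six‑membered ring locks C1=C10 as Z.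

Step 3
Reactants: 6 δ‑lactone
Product: 8 (2Z,5S,6E)‑N,8,8‑trimethoxy‑N,2,6‑trimethyl‑5‑(triethylsilyloxy)octa‑2,6‑dienamide, via hydroxy Weinreb amide 7 (not isolated)
Conditions: MeNH(OMe)·HCl + i‑PrMgCl (premixed), THF, −20 °C, then 6; then TESCl, imidazole, −20 °C → rt, same flask
Reagents that add atoms: N,O‑dimethylhydroxylamine hydrochloride, CNOC.Cl; chlorotriethylsilane, CC[Si](Cl)(CC)CC
Why: Weinreb aminolysis of the lactone by the magnesium amide leaves the Z alkene and C3 untouched, and silylating the magnesium alkoxide in the same flask prevents relactonisation (a chlorosilane is used because silyl triflates attack the acetal).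

Step 4
Reactants: 8 TES Weinreb amide
Product: 9 (2Z,5S,6E)‑8,8‑dimethoxy‑2,6‑dimethyl‑5‑(triethylsilyloxy)octa‑2,6‑dienal
Conditions: DIBAL‑H (1.3 equiv), THF, −78 °C; aq. Rochelle salt, 0 °C; used at once
Reagents that add atoms: none
Why: Weinreb amide reduction stops at the chelated tetrahedral aluminium intermediate, which releases the Z‑enal only on cold neutral work‑up, so over‑reduction and Z→E isomerisation are avoided.

Step 5
Reactants: 10 methyl (2E)‑2‑methylbut‑2‑enoate (methyl tiglate)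
Product: 11 tert‑butyl[(1‑methoxy‑2‑methylbuta‑1,3‑dien‑1‑yl)oxy]dimethylsilane (ketene acetal E/Z mixture, geometry irrelevant)
Conditions: LDA (commercial), THF–DMPU, −78 °C; TBSCl
Reagents that add atoms: tert‑butyldimethylsilyl chloride, CC(C)(C)[Si](C)(C)Cl
Why: Kinetic γ‑deprotonation of the enoate followed by O‑silylation gives the silyl dienol ether needed for the Mukaiyama step.

Step 6
Reactants: 9 Z‑enal; 11 silyl dienol ether
Product: 13 methyl (2E,5S,6Z,9S,10E)‑5‑hydroxy‑12,12‑dimethoxy‑2,6,10‑trimethyl‑9‑(triethylsilyloxy)dodeca‑2,6,10‑trienoate, via trichlorosilyl ether 12 (not isolated)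
Conditions: SiCl4 (1.1 equiv), (S,S)‑BINAM‑derived pentane‑1,5‑diyl‑linked bisphosphoramide (5 mol %), i‑Pr2NEt (10 mol %), CH2Cl2, −78 °C; sat. aq. NaHCO3
Reagents that add atoms: none
Why: Lewis‑base‑activated SiCl4 vinylogous Mukaiyama aldol reaction, in which the chiral siliconium ion binds the aldehyde and the dienolate reacts only at its γ‑carbon on the Si face (catalyst control over the remote C3 centre, sets 9S) to give the E‑enoate.

Step 7
Reactants: 13 alcohol
Product: 14 methyl (2E,5S,6Z,9S,10E)‑5‑(tert‑butyldimethylsilyloxy)‑12,12‑dimethoxy‑2,6,10‑trimethyl‑9‑(triethylsilyloxy)dodeca‑2,6,10‑trienoate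
Conditions: TBSCl, imidazole, DMAP (cat.), DMF, 35 °C
Reagents that add atoms: tert‑butyldimethylsilyl chloride, CC(C)(C)[Si](C)(C)Cl
Why: Standard silylation of the only free hydroxyl; the TBS (O9) / TES (O3) pair provides the later differentiation of the two allylic oxygens.

Step 8
Reactants: 14 bis‑silyl ether acetal
Product: 15 methyl (2E,5S,6Z,9S,10E)‑5‑(tert‑butyldimethylsilyloxy)‑9‑hydroxy‑2,6,10‑trimethyl‑12‑oxododeca‑2,6,10‑trienoate
Conditions: AcOH–THF–H2O (3:1:1), 0 °C → rt
Reagents that add atoms: water, O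
Why: In this mild acid hydrolysis the allylic dimethyl acetal and the secondary TES ether cleave much faster than the TBS ether, which frees the C6 enal and O3–H in one operation without touching a stereocentre.

Step 9
Reactants: 15 acyclic hydroxy enal ester
Product: 17 (3R,3aS,5S,6Z,9S,10E,11aS)‑5‑(tert‑butyldimethylsilyloxy)‑9‑hydroxy‑3,6,10‑trimethyl‑3a,4,5,8,9,11a‑hexahydrocyclodeca[b]furan‑2(3H)‑one, via monocyclic hydroxy ester 16 (not isolated)
Conditions: SmI2 (3 equiv, 0.1 M in THF), t‑BuOH (3 equiv), THF, −20 °C, 15 added by syringe pump over 8 h (final 2 mM), Ar; aq. NaHCO3/Na2S2O3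
Reagents that add atoms: none
Why: Proposed new method: divalent samarium reduces the enal to a samarium‑bound allylic ketyl that adds through C6 (attack through C4 would build a quaternary centre in an eight‑membered ring) to the β‑carbon C7 of the E‑enoate in a 10‑exo ketyl–olefin closure, whose usual anti transition state (O6 turned away from C11, with the C3 and C9 oxygens exo on the forming ring) gives the trans 6S,7S pair; a second electron gives the still open‑chain ester enolate, which t‑BuOH protonates anti to the bulky C6 carbinol carbon while A(1,3) strain holds H7 in the enolate plane (11R, the less stable epimer that protonation or hydride reduction of a closed lactone would not give); the samarium alkoxide then closes the trans‑fused γ‑lactone; the closest known reaction type is the SmI2 ketyl–enoate reductive coupling to γ‑butyrolactones, together with its eight‑membered‑ring and macrocyclic pinacol or Reformatsky variants.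

Step 10
Reactants: 17 hydroxy lactone; 18 (2R)‑2‑methylbutanoic acid
Product: 19 (3R,3aS,5S,6Z,9S,10E,11aS)‑5‑(tert‑butyldimethylsilyloxy)‑3,6,10‑trimethyl‑2‑oxo‑2,3,3a,4,5,8,9,11a‑octahydrocyclodeca[b]furan‑9‑yl (2R)‑2‑methylbutanoate
Conditions: DCC, DMAP (20 mol %), CH2Cl2, 0 °C → rt
Reagents that add atoms: none
Why: Steglich esterification of the only free hydroxyl proceeds with retention at C3, brings in the side‑chain stereocentre from the acid, and is mild enough not to epimerise C11 or C2′.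

Step 11
Reactants: 19 TBS ether
Product: 20 target, (3R,3aS,5S,6Z,9S,10E,11aS)‑5‑hydroxy‑3,6,10‑trimethyl‑2‑oxo‑2,3,3a,4,5,8,9,11a‑octahydrocyclodeca[b]furan‑9‑yl (2R)‑2‑methylbutanoate
Conditions: HF·pyridine, pyridine, THF, 0 °C → rt
Reagents that add atoms: none
Why: Pyridine‑buffered fluoride desilylation avoids the basic conditions that would cause C11 epimerisation, acyl migration or translactonisation, and the strong acid that would trigger transannular cyclisation of the 1,5‑diene.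

**Compound list**
1 | 2‑methylbut‑3‑enoic acid (racemic) | C=CC(C)C(=O)O | starting material
2 | phenol | Oc1ccccc1 | starting material
3 | phenyl 2‑methylbut‑3‑enoate (racemic) | C=CC(C)C(=O)Oc1ccccc1 | intermediate
4 | (2E)‑4,4‑dimethoxy‑2‑methylbut‑2‑enal | COC(OC)/C=C(\C)C=O | starting material
5 | phenyl (2Z,5S,6E)‑5‑hydroxy‑8,8‑dimethoxy‑2,6‑dimethylocta‑2,6‑dienoate | COC(OC)/C=C(\C)[C@@H](O)C/C=C(/C)C(=O)Oc1ccccc1 | intermediate
6 | (6S)‑6‑[(2E)‑4,4‑dimethoxybut‑2‑en‑2‑yl]‑3‑methyl‑5,6‑dihydro‑2H‑pyran‑2‑one | COC(OC)/C=C(\C)[C@@H]1CC=C(C)C(=O)O1 | intermediate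
7 | (2Z,5S,6E)‑5‑hydroxy‑N,8,8‑trimethoxy‑N,2,6‑trimethylocta‑2,6‑dienamide | COC(OC)/C=C(\C)[C@@H](O)C/C=C(/C)C(=O)N(C)OC | intermediate
8 | (2Z,5S,6E)‑N,8,8‑trimethoxy‑N,2,6‑trimethyl‑5‑(triethylsilyloxy)octa‑2,6‑dienamide | COC(OC)/C=C(\C)[C@@H](O[Si](CC)(CC)CC)C/C=C(/C)C(=O)N(C)OC | intermediate
9 | (2Z,5S,6E)‑8,8‑dimethoxy‑2,6‑dimethyl‑5‑(triethylsilyloxy)octa‑2,6‑dienal | COC(OC)/C=C(\C)[C@@H](O[Si](CC)(CC)CC)C/C=C(/C)C=O | intermediate
10 | methyl (2E)‑2‑methylbut‑2‑enoate | C/C=C(\C)C(=O)OC | starting material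
11 | tert‑butyl[(1‑methoxy‑2‑methylbuta‑1,3‑dien‑1‑yl)oxy]dimethylsilane | C=CC(C)=C(OC)O[Si](C)(C)C(C)(C)C | intermediate
12 | methyl (2E,5S,6Z,9S,10E)‑12,12‑dimethoxy‑2,6,10‑trimethyl‑5‑(trichlorosilyloxy)‑9‑(triethylsilyloxy)dodeca‑2,6,10‑trienoate | COC(OC)/C=C(\C)[C@@H](O[Si](CC)(CC)CC)C/C=C(/C)[C@@H](O[Si](Cl)(Cl)Cl)C/C=C(\C)C(=O)OC | intermediate
13 | methyl (2E,5S,6Z,9S,10E)‑5‑hydroxy‑12,12‑dimethoxy‑2,6,10‑trimethyl‑9‑(triethylsilyloxy)dodeca‑2,6,10‑trienoate | COC(OC)/C=C(\C)[C@@H](O[Si](CC)(CC)CC)C/C=C(/C)[C@@H](O)C/C=C(\C)C(=O)OC | intermediate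
14 | methyl (2E,5S,6Z,9S,10E)‑5‑(tert‑butyldimethylsilyloxy)‑12,12‑dimethoxy‑2,6,10‑trimethyl‑9‑(triethylsilyloxy)dodeca‑2,6,10‑trienoate | COC(OC)/C=C(\C)[C@@H](O[Si](CC)(CC)CC)C/C=C(/C)[C@@H](O[Si](C)(C)C(C)(C)C)C/C=C(\C)C(=O)OC | intermediate
15 | methyl (2E,5S,6Z,9S,10E)‑5‑(tert‑butyldimethylsilyloxy)‑9‑hydroxy‑2,6,10‑trimethyl‑12‑oxododeca‑2,6,10‑trienoate | O=C/C=C(\C)[C@@H](O)C/C=C(/C)[C@@H](O[Si](C)(C)C(C)(C)C)C/C=C(\C)C(=O)OC | intermediate
16 | methyl (2R)‑2‑[(1S,2S,3E,5S,7Z,9S)‑9‑(tert‑butyldimethylsilyloxy)‑2,5‑dihydroxy‑4,8‑dimethylcyclodeca‑3,7‑dien‑1‑yl]propanoate | O[C@H]1C/C=C(/C)[C@@H](O[Si](C)(C)C(C)(C)C)C[C@@H]([C@@H](C)C(=O)OC)[C@@H](/C=C/1C)O | intermediate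
17 | (3R,3aS,5S,6Z,9S,10E,11aS)‑5‑(tert‑butyldimethylsilyloxy)‑9‑hydroxy‑3,6,10‑trimethyl‑3a,4,5,8,9,11a‑hexahydrocyclodeca[b]furan‑2(3H)‑one | O[C@H]1C/C=C(/C)[C@@H](O[Si](C)(C)C(C)(C)C)C[C@@H]2[C@@H](/C=C/1C)OC(=O)[C@@H]2C | intermediate
18 | (2R)‑2‑methylbutanoic acid | CC[C@@H](C)C(=O)O | starting material
19 | 9‑O‑TBS ether of the target | CC[C@@H](C)C(=O)O[C@H]1C/C=C(/C)[C@@H](O[Si](C)(C)C(C)(C)C)C[C@@H]2[C@@H](/C=C/1C)OC(=O)[C@@H]2C | intermediate
20 | CNP0276536.1 | CC[C@@H](C)C(=O)O[C@H]1C/C=C(/C)[C@@H](O)C[C@@H]2[C@@H](/C=C/1C)OC(=O)[C@@H]2C | target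

**Totals**
Total step count: 11. Longest linear sequence: 10 steps (1, 2, 3, 4, 6, 7, 8, 9, 10, 11).

**Three steps most likely to fail**

Step 9 (ketyl–enoate macrocyclisation) carries the most risk.
- Possible failures: plain reduction or pinacol dimerisation of the enal, vinylogous loss of O3, slow addition to the α,β‑disubstituted acceptor, or poor control at C7 or C11.
- The fallback sets out from 9 and comes back at 17.
  - 9 undergoes the same vinylogous aldol reaction with the crotonate‑derived silyl dienolate F1 (from methyl crotonate, LDA, TBSCl). This gives the 13‑nor hydroxy trienoate F2.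
  - F2 is silylated to the 13‑nor TBS ether F3 and hydrolysed to the 13‑nor hydroxy enal F4.
  - SmI2 then closes F4 onto an α‑unsubstituted enoate, a far better acceptor for nucleophilic radicals, to give the 13‑nor lactone F5.
  - C13 is brought in last by alkylation. LDA (2.2 equiv) and MeI at −78 °C attack the closed lactone enolate on the face staggered between C6 and C8 and anti to H7.
  - The incoming group is now the methyl rather than the proton. It ends cis to C8 (11R), which gives 17.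

Step 2 (copper‑catalysed vinylogous aldol–lactonisation) uses an α‑branched donor.
- Possible failures: poorer γ/α selectivity or lower ee than for unbranched donors.
- The fallback sets out from 4 and comes back at 6.
  - Brown allylation of 4 with B‑allyldiisopinocampheylborane made from (+)‑α‑pinene gives the (4S)‑homoallylic alcohol F6.
  - Methacryloyl chloride with Et3N and DMAP gives the methacrylate F7.
  - Ring‑closing metathesis with the second‑generation Grubbs catalyst (toluene, 80 °C) gives 6. The Z geometry is again imposed by the six‑membered ring.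

Step 6 (vinylogous Mukaiyama aldol on the Z‑enal) exposes a sensitive substrate to a strong Lewis acid.
- Possible failures: Z→E isomerisation of 9, or ionisation of the allylic acetal by the siliconium Lewis acid.
- The fallback sets out from 9 and comes back at 13, and it uses no Lewis acid.
  - Brown allylation of 9 with the same (+)‑α‑pinene‑derived allylborane sets 9S and gives the homoallylic alcohol F8.
  - Cross metathesis of its only terminal alkene with excess methyl methacrylate (second‑generation Hoveyda–Grubbs catalyst, CH2Cl2, 40 °C) installs the E‑2‑methyl enoate and gives 13.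

**Further compounds**
F1 | step 9 | tert‑butyl[(1‑methoxybuta‑1,3‑dien‑1‑yl)oxy]dimethylsilane | C=CC=C(OC)O[Si](C)(C)C(C)(C)C
F2 | step 9 | methyl (2E,5S,6Z,9S,10E)‑5‑hydroxy‑12,12‑dimethoxy‑6,10‑dimethyl‑9‑(triethylsilyloxy)dodeca‑2,6,10‑trienoate | COC(OC)/C=C(\C)[C@@H](O[Si](CC)(CC)CC)C/C=C(/C)[C@@H](O)C/C=C/C(=O)OC
F3 | step 9 | methyl (2E,5S,6Z,9S,10E)‑5‑(tert‑butyldimethylsilyloxy)‑12,12‑dimethoxy‑6,10‑dimethyl‑9‑(triethylsilyloxy)dodeca‑2,6,10‑trienoate | COC(OC)/C=C(\C)[C@@H](O[Si](CC)(CC)CC)C/C=C(/C)[C@@H](O[Si](C)(C)C(C)(C)C)C/C=C/C(=O)OC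
F4 | step 9 | methyl (2E,5S,6Z,9S,10E)‑5‑(tert‑butyldimethylsilyloxy)‑9‑hydroxy‑6,10‑dimethyl‑12‑oxododeca‑2,6,10‑trienoate | O=C/C=C(\C)[C@@H](O)C/C=C(/C)[C@@H](O[Si](C)(C)C(C)(C)C)C/C=C/C(=O)OC
F5 | step 9 | (3aS,5S,6Z,9S,10E,11aS)‑5‑(tert‑butyldimethylsilyloxy)‑9‑hydroxy‑6,10‑dimethyl‑3a,4,5,8,9,11a‑hexahydrocyclodeca[b]furan‑2(3H)‑one | O[C@H]1C/C=C(/C)[C@@H](O[Si](C)(C)C(C)(C)C)C[C@@H]2[C@@H](/C=C/1C)OC(=O)C2
F6 | step 2 | (4S,5E)‑7,7‑dimethoxy‑5‑methylhepta‑1,5‑dien‑4‑ol | COC(OC)/C=C(\C)[C@@H](O)CC=C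
F7 | step 2 | (4S,5E)‑7,7‑dimethoxy‑5‑methylhepta‑1,5‑dien‑4‑yl 2‑methylprop‑2‑enoate | COC(OC)/C=C(\C)[C@@H](OC(=O)C(C)=C)CC=C
F8 | step 6 | (4S,5Z,8S,9E)‑11,11‑dimethoxy‑5,9‑dimethyl‑8‑(triethylsilyloxy)undeca‑1,5,9‑trien‑4‑ol | COC(OC)/C=C(\C)[C@@H](O[Si](CC)(CC)CC)C/C=C(/C)[C@@H](O)CC=C
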